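The δ-lactone of the dihydroisocoumarin is disconnected at C3–C4 and C1–O2. The feature used is the array O2–C3–C4: C3, which carries the ring oxygen, is the neighbour of benzylic C4, while the carbonyl C1 sits on C8a, ortho to the C4-bearing C4a, so the ring is a latent aldol of a homophthalic anhydride with an aldehyde. A squaramide-catalysed annulation of 5,8-bis(benzyloxy)isochromane-1,3-dione with (5S)-5-silyloxyhexanal makes both bonds, the lactone ring and the 3R centre in one operation; the C4 carboxyl left behind is removed by radical decarboxylation. Benzyl ethers on the arene and on the mevalonate unit permit one neutral hydrogenolysis at the end.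

Key step: step 8

Assumption: the route is written for the squaramide pseudoenantiomer that directs attack to the Si face of the aldehyde (3R); the sense would be checked on hexanal.

**Route**

Step 1
Reactants: 1 4,7-dimethoxyindan-1-one
Product: 2 4,7-dihydroxyindan-1-one
Conditions: BBr3 (3 equiv), CH2Cl2, −78 °C → rt; then H2O
Reagents that add atoms: none
Why: Lewis-acid O-demethylation of aryl methyl ethers with BBr3 is reliable on this simple acyl arene and frees both phenols at the cheapest stage, so that they can be re-masked as benzyl ethers that leave by hydrogenolysis at the end; no stereocentre is present.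

Step 2
Reactants: 2 4,7-dihydroxyindan-1-one
Product: 3 4,7-bis(benzyloxy)indan-1-one
Conditions: BnBr (2.5 equiv), K2CO3, DMF, 60 °C, N2
Reagents that add atoms: benzyl bromide, BrCc1ccccc1
Why: Williamson etherification of the two phenoxides is selective for oxygen because K2CO3 does not deprotonate the ketone α-position.

Step 3
Reactants: 3 4,7-bis(benzyloxy)indan-1-one; 4 diethyl oxalate
Product: 6 3,6-bis(benzyloxy)-2-(carboxymethyl)benzoic acid, via 2-ethoxalylindanone 5 (not isolated)
Conditions: NaOEt, EtOH/toluene, 0 °C → rt; then aq. NaOH, 30% H2O2, 10–35 °C; then HCl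
Reagents that add atoms: hydrogen peroxide, OO; water, O
Why: A crossed Claisen condensation with the non-enolisable oxalate acylates C2 of the indanone, and alkaline hydrogen peroxide then cleaves the resulting tricarbonyl array at C1–C2 and at the C2–oxalyl bond, which turns C1 and C2 into the aryl and acetic carboxyl groups (the classical indanone to homophthalic acid degradation) under conditions that aryl benzyl ethers tolerate.

Step 4
Reactants: 6 3,6-bis(benzyloxy)-2-(carboxymethyl)benzoic acid
Product: 7 5,8-bis(benzyloxy)isochromane-1,3-dione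
Conditions: Ac2O, toluene, 90 °C; evaporate
Reagents that add atoms: none
Why: Cyclodehydration of the diacid by acyl exchange with acetic anhydride closes the six-membered cyclic anhydride, and the absence of base avoids C-acetylation at the acidic C4 position.

Step 5
Reactants: 8 (S)-propylene oxide; 9 but-3-enylmagnesium bromide
Product: 10 (2S)-hept-6-en-2-ol
Conditions: CuI (10 mol %), THF, −30 → 0 °C; aq. NH4Cl
Reagents that add atoms: none
Why: Copper-catalysed Grignard opening of the terminal epoxide proceeds by SN2 attack at the unsubstituted carbon, so the oxygen-bearing stereocentre of 8 is not touched and becomes the 2S carbinol.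

Step 6
Reactants: 10 (2S)-hept-6-en-2-ol
Product: 11 tert-butyl[(2S)-hept-6-en-2-yloxy]dimethylsilane
Conditions: TBSCl, imidazole, DMF, rt
Reagents that add atoms: tert-butyldimethylsilyl chloride, CC(C)(C)[Si](C)(C)Cl
Why: Standard silyl ether formation masks the secondary hydroxyl for the ozonolysis and the amine-catalysed annulation, and the group can later be removed by fluoride without touching benzyl ethers or the lactone.

Step 7
Reactants: 11 tert-butyl[(2S)-hept-6-en-2-yloxy]dimethylsilane
Product: 13 (5S)-5-(tert-butyldimethylsilyloxy)hexanal, via secondary ozonide 12 (not isolated)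
Conditions: O3, CH2Cl2, −78 °C; then PPh3, −78 °C → rt
Reagents that add atoms: ozone, [O-][O+]=O
Why: Ozonolysis with reductive work-up cuts the terminal alkene to the aldehyde one carbon shorter, the silyl ether is inert, and the stereocentre is not α to the new carbonyl and cannot epimerise.

Step 8
Reactants: 7 5,8-bis(benzyloxy)isochromane-1,3-dione; 13 (5S)-5-(tert-butyldimethylsilyloxy)hexanal
Product: 14 (3R)-5,8-bis(benzyloxy)-3-[(4S)-4-(tert-butyldimethylsilyloxy)pentyl]-1-oxoisochromane-4-carboxylic acid (mixture of C4 epimers)
Conditions: 9-amino-9-deoxy-epi-quinidine or 9-amino-9-deoxy-epi-quinine 3,5-bis(trifluoromethyl)phenyl squaramide (10 mol %, the pseudoenantiomer that delivers the 3R configuration), MTBE, −15 °C → rt; 1 M HCl wash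
Reagents that add atoms: none
Why: The quinuclidine nitrogen of the catalyst deprotonates the doubly activated C4–H of anhydride 7 while the squaramide N–H pair binds the aldehyde carbonyl, so the ion-paired enolate adds through C4 to the Si face of 13 and forms C3–C4. The C3 alkoxide then attacks the aroyl carbonyl C1 in a 6-exo-trig addition–elimination that closes the δ-lactone (C1–O2) and releases the C4 carboxylate, which makes the sequence irreversible. The closest known reaction type is the organocatalytic enantioselective Tamura-type formal cycloaddition of homophthalic anhydrides with aldehydes to 1-oxoisochromane-4-carboxylic acids. C3 is set as R by the chiral pocket of the catalyst, because the silyloxy centre of 13 lies four carbons from the carbonyl and gives no useful bias, whereas C4 forms as a mixture that does not matter since step 9 erases that centre. The step needs deprotonation of the anhydride in preference to the aldehyde α-position (secured by the much higher acidity of C4–H towards a tertiary amine, which keeps self-aldol slow) and acyl transfer at C1 only (secured because attack at the aliphatic anhydride carbonyl would give a four-membered lactone).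

Step 9
Reactants: 14 (3R)-5,8-bis(benzyloxy)-3-[(4S)-4-(tert-butyldimethylsilyloxy)pentyl]-1-oxoisochromane-4-carboxylic acid
Product: 16 (3R)-5,8-bis(benzyloxy)-3-[(4S)-4-(tert-butyldimethylsilyloxy)pentyl]isochroman-1-one, via Barton ester 15 (not isolated)
Conditions: N-hydroxypyridine-2-thione, DCC, CH2Cl2, 0 °C, dark; then t-BuSH (excess), hν (tungsten lamp), 0 °C → rt
Reagents that add atoms: none
Why: In this Barton reductive decarboxylation, light cleaves the N–O bond of the thiohydroxamate ester, loss of CO2 gives the benzylic C4 radical and hydrogen transfer from the thiol gives the CH2 group from either C4 epimer, while the radical (not anionic) pathway avoids β-elimination of the lactone oxygen and leaves C3 untouched.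

Step 10
Reactants: 16 (3R)-5,8-bis(benzyloxy)-3-[(4S)-4-(tert-butyldimethylsilyloxy)pentyl]isochroman-1-one
Product: 17 (3R)-5,8-bis(benzyloxy)-3-[(4S)-4-hydroxypentyl]isochroman-1-one
Conditions: HF·pyridine, THF, 0 °C → rt
Reagents that add atoms: none
Why: Fluoride-mediated desilylation is selective because benzyl ethers and the aryl lactone are inert to HF·pyridine and no base is present that could open the lactone.

Step 11
Reactants: 18 (R)-mevalonolactone
Product: 20 (3R)-5-(benzyloxy)-3-hydroxy-3-methylpentanoic acid, via sodium (R)-mevalonate 19 (not isolated)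
Conditions: NaOH (1.0 equiv), H2O/MeOH, rt; evaporate, dry; NaH (1.1 equiv), BnBr (1.05 equiv), DMF, 0 °C → rt; aq. NaOH; HCl to pH 3
Reagents that add atoms: sodium hydroxide, [Na+].[OH-]; benzyl bromide, BrCc1ccccc1
Why: Saponification opens the δ-lactone, and in the resulting hydroxy carboxylate one equivalent of NaH forms the primary alkoxide, which is far more nucleophilic than the carboxylate or the hindered tertiary hydroxyl, so a Williamson benzylation caps O5 only (any benzyl ester is cleaved in the basic work-up) and the quaternary R centre is not touched.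

Step 12
Reactants: 17 (3R)-5,8-bis(benzyloxy)-3-[(4S)-4-hydroxypentyl]isochroman-1-one; 20 (3R)-5-(benzyloxy)-3-hydroxy-3-methylpentanoic acid
Product: 21 (2S)-5-[(3R)-5,8-bis(benzyloxy)-1-oxoisochroman-3-yl]pentan-2-yl (3R)-5-(benzyloxy)-3-hydroxy-3-methylpentanoate
Conditions: DIC, DMAP (0.2 equiv), CH2Cl2, 0 °C → rt
Reagents that add atoms: none
Why: Steglich esterification acylates the secondary alcohol of 17, while the tertiary hydroxyl of 20 is too hindered to compete and the primary one is blocked as its benzyl ether, so neither self-acylation nor closure to mevalonolactone can occur, and all stereocentres stay as they are because the bond is made at oxygen.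

Step 13
Reactants: 21 (2S)-5-[(3R)-5,8-bis(benzyloxy)-1-oxoisochroman-3-yl]pentan-2-yl (3R)-5-(benzyloxy)-3-hydroxy-3-methylpentanoate
Product: 22 aspergimarin C, (2S)-5-[(3R)-5,8-dihydroxy-1-oxoisochroman-3-yl]pentan-2-yl (3R)-3,5-dihydroxy-3-methylpentanoate
Conditions: H2 (1 atm), Pd(OH)2/C, EtOAc/EtOH, rt; filtration under argon
Reagents that add atoms: none
Why: Catalytic hydrogenolysis removes the two aryl benzyl ethers and the primary benzyl ether in one neutral operation, so the 5-hydroxy ester, which could lactonise with loss of the side-chain alcohol under acid or base, is exposed only at the very end, and the lactone (whose C3–O bond is not benzylic) and the three stereocentres are untouched.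

**Compound list**

1 | 4,7-dimethoxyindan-1-one | COc1ccc(OC)c2c1CCC2=O | starting material
2 | 4,7-dihydroxyindan-1-one | Oc1ccc(O)c2c1CCC2=O | intermediate
3 | 4,7-bis(benzyloxy)indan-1-one | O=C1CCc2c(OCc3ccccc3)ccc(OCc3ccccc3)c21 | intermediate
4 | diethyl oxalate | CCOC(=O)C(=O)OCC | starting material
5 | ethyl 2-[4,7-bis(benzyloxy)-1-oxoindan-2-yl]-2-oxoacetate | CCOC(=O)C(=O)C1Cc2c(OCc3ccccc3)ccc(OCc3ccccc3)c2C1=O | intermediate (not isolated)
6 | 3,6-bis(benzyloxy)-2-(carboxymethyl)benzoic acid | OC(=O)Cc1c(OCc2ccccc2)ccc(OCc2ccccc2)c1C(=O)O | intermediate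
7 | 5,8-bis(benzyloxy)isochromane-1,3-dione | O=C1Cc2c(OCc3ccccc3)ccc(OCc3ccccc3)c2C(=O)O1 | intermediate
8 | (S)-propylene oxide | C[C@H]1CO1 | starting material
9 | but-3-enylmagnesium bromide | C=CCC[Mg]Br | starting material
10 | (2S)-hept-6-en-2-ol | C[C@@H](CCCC=C)O | intermediate
11 | tert-butyl[(2S)-hept-6-en-2-yloxy]dimethylsilane | C[C@@H](CCCC=C)O[Si](C)(C)C(C)(C)C | intermediate
12 | 3-[(4S)-4-(tert-butyldimethylsilyloxy)pentyl]-1,2,4-trioxolane | C[C@@H](CCCC1OCOO1)O[Si](C)(C)C(C)(C)C | intermediate (not isolated)
13 | (5S)-5-(tert-butyldimethylsilyloxy)hexanal | C[C@@H](CCCC=O)O[Si](C)(C)C(C)(C)C | intermediate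
14 | (3R)-5,8-bis(benzyloxy)-3-[(4S)-4-(tert-butyldimethylsilyloxy)pentyl]-1-oxoisochromane-4-carboxylic acid (C4 epimers) | C[C@@H](CCC[C@@H]1C(C(=O)O)c2c(OCc3ccccc3)ccc(OCc3ccccc3)c2C(=O)O1)O[Si](C)(C)C(C)(C)C | intermediate
15 | 2-thioxopyridin-1(2H)-yl (3R)-5,8-bis(benzyloxy)-3-[(4S)-4-(tert-butyldimethylsilyloxy)pentyl]-1-oxoisochromane-4-carboxylate | C[C@@H](CCC[C@@H]1C(C(=O)On4ccccc4=S)c2c(OCc3ccccc3)ccc(OCc3ccccc3)c2C(=O)O1)O[Si](C)(C)C(C)(C)C | intermediate (not isolated)
16 | (3R)-5,8-bis(benzyloxy)-3-[(4S)-4-(tert-butyldimethylsilyloxy)pentyl]isochroman-1-one | C[C@@H](CCC[C@@H]1Cc2c(OCc3ccccc3)ccc(OCc3ccccc3)c2C(=O)O1)O[Si](C)(C)C(C)(C)C | intermediate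
17 | (3R)-5,8-bis(benzyloxy)-3-[(4S)-4-hydroxypentyl]isochroman-1-one | C[C@@H](CCC[C@@H]1Cc2c(OCc3ccccc3)ccc(OCc3ccccc3)c2C(=O)O1)O | intermediate
18 | (R)-mevalonolactone | C[C@@]1(O)CCOC(=O)C1 | starting material
19 | sodium (3R)-3,5-dihydroxy-3-methylpentanoate | [Na+].[O-]C(=O)C[C@](C)(O)CCO | intermediate (not isolated)
20 | (3R)-5-(benzyloxy)-3-hydroxy-3-methylpentanoic acid | OC(=O)C[C@](C)(O)CCOCc1ccccc1 | intermediate
21 | (2S)-5-[(3R)-5,8-bis(benzyloxy)-1-oxoisochroman-3-yl]pentan-2-yl (3R)-5-(benzyloxy)-3-hydroxy-3-methylpentanoate | C[C@@H](CCC[C@@H]1Cc2c(OCc3ccccc3)ccc(OCc3ccccc3)c2C(=O)O1)OC(=O)C[C@](C)(O)CCOCc1ccccc1 | intermediate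
22 | aspergimarin C | C[C@@H](CCC[C@@H]1Cc2c(O)ccc(O)c2C(=O)O1)OC(=O)C[C@](C)(O)CCO | target

**Count and risks**

Total step count: 13. Longest linear sequence: 9 steps (1, 2, 3, 4, 8, 9, 10, 12, 13).

Steps most likely to fail:

1. Step 8. Facial discrimination may be insufficient, or C–C bond formation and acyl transfer may be slowed by the two benzyloxy groups flanking the reacting positions, so that amine-induced self-condensation of the enolisable aldehyde takes over. A poor ratio would be hard to repair later because the C3 epimer differs only in a remote 1,5-relationship. The fallback sets out from 11 and comes back at 16, and takes C3 from a resolved epoxide instead of from catalysis. Alkene 11 is epoxidised with mCPBA to tert-butyldimethyl{[(2S)-5-(oxiran-2-yl)pentan-2-yl]oxy}silane F1 as a mixture of oxirane epimers. Hydrolytic kinetic resolution with the (salen)Co(III)OAc enantiomer that hydrates the 2S oxirane leaves the (2R)-oxirane F2 and converts the other epimer into the diol F3, which is removed by chromatography. Separately, commercial 1,4-bis(benzyloxy)-2-bromobenzene F4 is lithiated with LDA at −78 °C between bromine and the benzyloxy group and trapped with methyl chloroformate to give methyl 3,6-bis(benzyloxy)-2-bromobenzoate F5. Bromine–magnesium exchange on F5 (iPrMgCl·LiCl, THF, −20 °C) and CuI-catalysed opening of F2 at its CH2 terminus give a magnesium alkoxide that closes onto the neighbouring ester on warming. This delivers 16 directly, so that steps 7 to 9 are not needed.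

2. Step 9. The stabilised benzylic C4 radical may be captured at the thiocarbonyl sulfur of the thiohydroxamate faster than it takes hydrogen from the thiol, which diverts material to a pyridyl sulfide. The fallback sets out from 14 and comes back at 16, and uses decarbonylation of an acyl radical with a stannane as the only radical trap. Acid 14 is converted with diphenyl diselenide and Bu3P (CH2Cl2, rt) into the Se-phenyl selenoester F6. Treatment with Bu3SnH and AIBN in benzene at 80 °C generates the acyl radical, which loses CO rapidly because the resulting radical is benzylic, and hydrogen transfer from the stannane gives 16.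

3. Step 11. Site selectivity of the alkylation may be lost (benzylation at the carboxylate or at the tertiary alkoxide, or incomplete alkoxide formation from a poorly soluble salt). The fallback sets out from 19 (made from 18 as in step 11) and comes back at 22, and changes the O5 protecting group to silicon. Salt 19 is treated with TBSCl and imidazole in DMF to give the silyl ester silyl ether F7, whose silyl ester is cleaved with K2CO3 in aqueous methanol to give (3R)-5-(tert-butyldimethylsilyloxy)-3-hydroxy-3-methylpentanoic acid F8. Esterification of F8 with 17 (DIC, DMAP) gives the silyl-protected ester F9. HF·pyridine in THF at 0 °C gives the diol F10, and hydrogenolysis of its two aryl benzyl ethers under the conditions of step 13 gives 22.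

Further compounds

F1 | step 8 | tert-butyldimethyl{[(2S)-5-(oxiran-2-yl)pentan-2-yl]oxy}silane (both oxirane epimers) | C[C@@H](CCCC1CO1)O[Si](C)(C)C(C)(C)C
F2 | step 8 | tert-butyldimethyl({(2S)-5-[(2R)-oxiran-2-yl]pentan-2-yl}oxy)silane | C[C@@H](CCC[C@@H]1CO1)O[Si](C)(C)C(C)(C)C
F3 | step 8 | (2S,6S)-6-(tert-butyldimethylsilyloxy)heptane-1,2-diol | C[C@@H](CCC[C@H](O)CO)O[Si](C)(C)C(C)(C)C
F4 | step 8 | 1,4-bis(benzyloxy)-2-bromobenzene (purchased) | Brc1cc(OCc2ccccc2)ccc1OCc1ccccc1
F5 | step 8 | methyl 3,6-bis(benzyloxy)-2-bromobenzoate | COC(=O)c1c(Br)c(OCc2ccccc2)ccc1OCc1ccccc1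
F6 | step 9 | Se-phenyl (3R)-5,8-bis(benzyloxy)-3-[(4S)-4-(tert-butyldimethylsilyloxy)pentyl]-1-oxoisochromane-4-carboselenoate (C4 epimers) | C[C@@H](CCC[C@@H]1C(C(=O)[Se]c4ccccc4)c2c(OCc3ccccc3)ccc(OCc3ccccc3)c2C(=O)O1)O[Si](C)(C)C(C)(C)C
F7 | step 11 | tert-butyldimethylsilyl (3R)-5-(tert-butyldimethylsilyloxy)-3-hydroxy-3-methylpentanoate | CC(C)(C)[Si](C)(C)OC(=O)C[C@](C)(O)CCO[Si](C)(C)C(C)(C)C
F8 | step 11 | (3R)-5-(tert-butyldimethylsilyloxy)-3-hydroxy-3-methylpentanoic acid | OC(=O)C[C@](C)(O)CCO[Si](C)(C)C(C)(C)C
F9 | step 11 | (2S)-5-[(3R)-5,8-bis(benzyloxy)-1-oxoisochroman-3-yl]pentan-2-yl (3R)-5-(tert-butyldimethylsilyloxy)-3-hydroxy-3-methylpentanoate | C[C@@H](CCC[C@@H]1Cc2c(OCc3ccccc3)ccc(OCc3ccccc3)c2C(=O)O1)OC(=O)C[C@](C)(O)CCO[Si](C)(C)C(C)(C)C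
F10 | step 11 | (2S)-5-[(3R)-5,8-bis(benzyloxy)-1-oxoisochroman-3-yl]pentan-2-yl (3R)-3,5-dihydroxy-3-methylpentanoate | C[C@@H](CCC[C@@H]1Cc2c(OCc3ccccc3)ccc(OCc3ccccc3)c2C(=O)O1)OC(=O)C[C@](C)(O)CCO
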